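**Plan**

- Retrosynthesis: the two gallate esters at O7 and O3' are cut first, then the aryl ether O1–C8a of ring C, then C2–C1' (aryl Grignard on a Weinreb amide) and C3–C4 (benzylation of a chiral glycolate enolate).
- Enabling feature: O1–C8a joins the benzylic C2 oxygen to a ring A carbon that is meta to both C5–O and C7–O, so C8a can be carried as the bromide of 5-bromoresorcinol and closed by intramolecular palladium-catalysed O-arylation.
- Forward: the ring A benzylic bromide (O7 as MOM, O5 as benzyl, told apart through the hydrogen bond to the ortho formyl group) and the ring B aryl bromide are made separately. The chain is joined at C3–C4, then at C2–C1'; ring C closes; the MOM groups are exchanged for galloyl groups and hydrogenolysis ends the route.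
- Stereochemistry: C3 (S) comes from the (R)-4-benzyloxazolidinone-directed enolate alkylation; C2 (R) comes from a zinc-chelate-controlled ketone reduction (anti). Both pass unchanged through a ring closure that breaks no bond at C2 or C3.

Key step: step 14

Assumption: flavan numbering is used (O1, C2, C3, C4, C4a, C5 to C8, C8a; ring B primed), and (R)-4-benzyloxazolidin-2-one and 3,4,5-tris(benzyloxy)benzoic acid are taken as purchased.

**Ring A fragment**

Step 1
Reactants: 1 5-bromoresorcinol
Product: 3 2-bromo-4,6-dihydroxybenzaldehyde, via iminium chloride 2 (not isolated)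
Conditions: POCl3, DMF, MeCN, 0 °C to rt; then H2O, 50 °C
Reagents that add atoms: N,N-dimethylformamide CN(C)C=O; water O
Why: Vilsmeier–Haack formylation of the resorcinol should attack C4, para to one hydroxyl and ortho to the other as in orcinol, rather than the flanked C2, and hydrolysis of the iminium salt releases the aldehyde.

Step 2
Reactants: 3 2-bromo-4,6-dihydroxybenzaldehyde
Product: 4 2-bromo-6-hydroxy-4-(methoxymethoxy)benzaldehyde
Conditions: MOMCl (1.05 equiv), i-Pr2NEt, CH2Cl2, 0 °C
Reagents that add atoms: chloromethyl methyl ether COCCl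
Why: Williamson-type MOM ether formation should go at the more acidic hydroxyl para to the formyl group, because the ortho hydroxyl is held in a hydrogen bond to the carbonyl oxygen.

Step 3
Reactants: 4 2-bromo-6-hydroxy-4-(methoxymethoxy)benzaldehyde
Product: 5 2-(benzyloxy)-6-bromo-4-(methoxymethoxy)benzaldehyde
Conditions: BnBr, K2CO3, DMF, 60 °C
Reagents that add atoms: benzyl bromide BrCc1ccccc1
Why: Williamson ether synthesis on the remaining hydrogen-bonded phenol under carbonate/DMF conditions leaves the later O5 and O7 with different protecting groups.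

Step 4
Reactants: 5 2-(benzyloxy)-6-bromo-4-(methoxymethoxy)benzaldehyde
Product: 6 [2-(benzyloxy)-6-bromo-4-(methoxymethoxy)phenyl]methanol
Conditions: NaBH4, MeOH/THF, 0 °C
Reagents that add atoms: none
Why: Borohydride reduction of the aldehyde leaves the aryl bromide, the MOM acetal and the benzyl ether untouched.

Step 5
Reactants: 6 [2-(benzyloxy)-6-bromo-4-(methoxymethoxy)phenyl]methanol
Product: 7 1-(benzyloxy)-3-bromo-2-(bromomethyl)-5-(methoxymethoxy)benzene
Conditions: CBr4, PPh3, CH2Cl2, 0 °C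
Reagents that add atoms: carbon tetrabromide BrC(Br)(Br)Br
Why: Appel bromination converts the benzylic alcohol to the bromide under neutral conditions that spare the MOM acetal, and the electron-rich bromide is to be used at once without storage.

**Ring B fragment**

Step 6
Reactants: 8 5-bromosalicylaldehyde
Product: 9 2-(benzyloxy)-5-bromobenzaldehyde
Conditions: BnBr, K2CO3, DMF, rt
Reagents that add atoms: benzyl bromide BrCc1ccccc1
Why: Williamson ether synthesis on the phenol fixes the benzyl group on the oxygen that becomes O4'.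

Step 7
Reactants: 9 2-(benzyloxy)-5-bromobenzaldehyde
Product: 11 2-(benzyloxy)-5-bromophenol, via aryl formate 10 (not isolated)
Conditions: mCPBA, CH2Cl2, rt; then K2CO3 (cat.), MeOH, rt
Reagents that add atoms: 3-chloroperoxybenzoic acid OOC(=O)c1cccc(Cl)c1
Why: Baeyer–Villiger (Dakin-type) oxidation, in which the electron-rich aryl group migrates to give the aryl formate, followed by mild methanolysis, turns the formyl carbon into the hydroxyl that becomes O3'.

Step 8
Reactants: 11 2-(benzyloxy)-5-bromophenol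
Product: 12 1-(benzyloxy)-4-bromo-2-(methoxymethoxy)benzene
Conditions: MOMCl, i-Pr2NEt, CH2Cl2, 0 °C to rt
Reagents that add atoms: chloromethyl methyl ether COCCl
Why: MOM ether formation on the free phenol gives O3' the same acid-labile group as O7, so both can later be freed together.

**Chain assembly**

Step 9
Reactants: 13 (R)-4-benzyloxazolidin-2-one; 14 benzyloxyacetyl chloride
Product: 16 (R)-4-benzyl-3-[(benzyloxy)acetyl]oxazolidin-2-one, via lithium oxazolidinide 15 (not isolated)
Conditions: n-BuLi, THF, −78 °C; then 14, −78 to 0 °C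
Reagents that add atoms: none
Why: N-acylation of the lithiated oxazolidinone by the acid chloride at low temperature is the standard entry to glycolyl imides.

Step 10
Reactants: 16 (R)-4-benzyl-3-[(benzyloxy)acetyl]oxazolidin-2-one; 7 1-(benzyloxy)-3-bromo-2-(bromomethyl)-5-(methoxymethoxy)benzene
Product: 18 (R)-4-benzyl-3-[(S)-2-(benzyloxy)-3-[2-(benzyloxy)-6-bromo-4-(methoxymethoxy)phenyl]propanoyl]oxazolidin-2-one, via sodium enolate 17 (not isolated)
Conditions: NaN(SiMe3)2, THF, −78 °C; then 7, −78 to −40 °C (16 in excess)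
Reagents that add atoms: none
Why: Evans asymmetric alkylation of the chelated sodium Z-enolate, in which the C4 benzyl group of the (R)-auxiliary shields one face and the benzylic bromide adds to the other, should set the future C3 as (S).

Step 11
Reactants: 18 (R)-4-benzyl-3-[(S)-2-(benzyloxy)-3-[2-(benzyloxy)-6-bromo-4-(methoxymethoxy)phenyl]propanoyl]oxazolidin-2-one
Product: 19 (S)-2-(benzyloxy)-3-[2-(benzyloxy)-6-bromo-4-(methoxymethoxy)phenyl]-N-methoxy-N-methylpropanamide
Conditions: MeNH(OMe)·HCl, AlMe3, CH2Cl2, 0 °C to rt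
Reagents that add atoms: N,O-dimethylhydroxylamine hydrochloride CNOC.Cl
Why: Weinreb transamidation by the aluminium amide made from AlMe3 and the amine salt should attack the exocyclic carbonyl and release the auxiliary without touching the α-stereocentre.

Step 12
Reactants: 19 (S)-2-(benzyloxy)-3-[2-(benzyloxy)-6-bromo-4-(methoxymethoxy)phenyl]-N-methoxy-N-methylpropanamide; 12 1-(benzyloxy)-4-bromo-2-(methoxymethoxy)benzene
Product: 21 (S)-2-(benzyloxy)-1-[4-(benzyloxy)-3-(methoxymethoxy)phenyl]-3-[2-(benzyloxy)-6-bromo-4-(methoxymethoxy)phenyl]propan-1-one, via arylmagnesium bromide 20 (not isolated)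
Conditions: 12, Mg, I2 (cat.), THF, 40 °C; then 19, THF, −20 to 0 °C; aq. NH4Cl
Reagents that add atoms: none
Why: Grignard addition to the Weinreb amide stops at the chelated tetrahedral adduct and gives the aryl ketone on work-up, and a magnesium reagent (not an aryllithium) is chosen so that the ring A bromide is not exchanged.

Step 13
Reactants: 21 (S)-2-(benzyloxy)-1-[4-(benzyloxy)-3-(methoxymethoxy)phenyl]-3-[2-(benzyloxy)-6-bromo-4-(methoxymethoxy)phenyl]propan-1-one
Product: 22 (1R,2S)-2-(benzyloxy)-1-[4-(benzyloxy)-3-(methoxymethoxy)phenyl]-3-[2-(benzyloxy)-6-bromo-4-(methoxymethoxy)phenyl]propan-1-ol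
Conditions: Zn(BH4)2, Et2O/CH2Cl2, −20 °C
Reagents that add atoms: none
Why: Chelation-controlled (Cram-chelate) reduction, in which zinc bridges the carbonyl and α-benzyloxy oxygens and hydride adds from the face of the α-hydrogen, should give the anti (1R,2S) alcohol and so set C2.

**Ring closure and end game**

Step 14
Reactants: 22 (1R,2S)-2-(benzyloxy)-1-[4-(benzyloxy)-3-(methoxymethoxy)phenyl]-3-[2-(benzyloxy)-6-bromo-4-(methoxymethoxy)phenyl]propan-1-ol
Product: 23 (2R,3S)-3,5-bis(benzyloxy)-2-[4-(benzyloxy)-3-(methoxymethoxy)phenyl]-7-(methoxymethoxy)chromane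
Conditions: Pd(OAc)2 (5 mol %), 2-(di-tert-butylphosphino)-1,1'-binaphthyl (6 mol %), Cs2CO3, toluene, 80 °C
Reagents that add atoms: none
Why: Zerovalent palladium, formed in situ from Pd(OAc)2 and the phosphine, inserts into the C8a–Br bond, Cs2CO3 exchanges bromide for the C2 alkoxide to give a seven-membered aryl(alkoxo) divalent palladium chelate, and C–O reductive elimination forms O1–C8a. The closest known reaction type is the intramolecular Buchwald–Hartwig etherification of 3-(2-bromoaryl)propanols bearing secondary hydroxyls to chromans. Ring C closes as a six-membered ring by reductive elimination from that oxapalladacycle, formally a 6-exo attack of O1 on C8a. No stereocentre is created: neither the C2–O nor the C3–O bond is broken, so the (1R,2S) configuration of 22 becomes (2R,3S) with retention and no benzylic cation at C2 arises. The step needs C–O reductive elimination to outrun β-hydride elimination of the secondary benzylic alkoxide, which the bulky, electron-rich di-tert-butyl biaryl phosphine should enforce; the C2 hydroxyl is the only free hydroxyl and C8a–Br the only aryl halide in 22, so no other coupling site competes.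

Step 15
Reactants: 23 (2R,3S)-3,5-bis(benzyloxy)-2-[4-(benzyloxy)-3-(methoxymethoxy)phenyl]-7-(methoxymethoxy)chromane
Product: 24 (2R,3S)-3,5-bis(benzyloxy)-2-[4-(benzyloxy)-3-hydroxyphenyl]chroman-7-ol
Conditions: HCl (2 M in MeOH), THF, 40 °C
Reagents that add atoms: none
Why: Acid-catalysed acetal exchange with methanol (MOM cleavage) should free the O7 and O3' phenols, while the benzyl ethers and the ring C ether, whose C2 aryl group still carries a benzylated O4', withstand these mild conditions.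

Step 16
Reactants: 24 (2R,3S)-3,5-bis(benzyloxy)-2-[4-(benzyloxy)-3-hydroxyphenyl]chroman-7-ol; 25 3,4,5-tris(benzyloxy)benzoic acid
Product: 26 (2R,3S)-3,5-bis(benzyloxy)-2-[4-(benzyloxy)-3-[3,4,5-tris(benzyloxy)benzoyloxy]phenyl]chroman-7-yl 3,4,5-tris(benzyloxy)benzoate
Conditions: 25 (2.4 equiv), EDC·HCl, DMAP, CH2Cl2, rt
Reagents that add atoms: none
Why: Steglich-type carbodiimide/DMAP esterification acylates the only two free hydroxyls of 24, the O7 and O3' phenols.

Step 17
Reactants: 26 (2R,3S)-3,5-bis(benzyloxy)-2-[4-(benzyloxy)-3-[3,4,5-tris(benzyloxy)benzoyloxy]phenyl]chroman-7-yl 3,4,5-tris(benzyloxy)benzoate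
Product: 27 catechin 7,3'-di-O-gallate
Conditions: H2 (1 atm), Pd(OH)2/C, THF/MeOH, rt
Reagents that add atoms: none
Why: Catalytic hydrogenolysis should remove all nine benzyl ethers under neutral conditions that leave the aryl gallate esters and both stereocentres intact and supply no base that could shift the 3'-gallate to O4'.

**Compound list**

1 | 5-bromoresorcinol | Oc1cc(O)cc(Br)c1 | starting material
2 | [(2-bromo-4,6-dihydroxyphenyl)methylidene]dimethyliminium chloride | C[N+](C)=Cc1c(O)cc(O)cc1Br.[Cl-] | intermediate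
3 | 2-bromo-4,6-dihydroxybenzaldehyde | O=Cc1c(O)cc(O)cc1Br | intermediate
4 | 2-bromo-6-hydroxy-4-(methoxymethoxy)benzaldehyde | COCOc1cc(O)c(C=O)c(Br)c1 | intermediate
5 | 2-(benzyloxy)-6-bromo-4-(methoxymethoxy)benzaldehyde | COCOc1cc(OCc2ccccc2)c(C=O)c(Br)c1 | intermediate
6 | [2-(benzyloxy)-6-bromo-4-(methoxymethoxy)phenyl]methanol | COCOc1cc(OCc2ccccc2)c(CO)c(Br)c1 | intermediate
7 | 1-(benzyloxy)-3-bromo-2-(bromomethyl)-5-(methoxymethoxy)benzene | COCOc1cc(OCc2ccccc2)c(CBr)c(Br)c1 | intermediate
8 | 5-bromosalicylaldehyde | O=Cc1cc(Br)ccc1O | starting material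
9 | 2-(benzyloxy)-5-bromobenzaldehyde | O=Cc1cc(Br)ccc1OCc1ccccc1 | intermediate
10 | 2-(benzyloxy)-5-bromophenyl formate | O=COc1cc(Br)ccc1OCc1ccccc1 | intermediate
11 | 2-(benzyloxy)-5-bromophenol | Oc1cc(Br)ccc1OCc1ccccc1 | intermediate
12 | 1-(benzyloxy)-4-bromo-2-(methoxymethoxy)benzene | COCOc1cc(Br)ccc1OCc1ccccc1 | intermediate
13 | (R)-4-benzyloxazolidin-2-one | O=C1OC[C@@H](Cc2ccccc2)N1 | starting material
14 | benzyloxyacetyl chloride | O=C(Cl)COCc1ccccc1 | starting material
15 | lithium (R)-4-benzyl-2-oxooxazolidin-3-ide | [Li+].O=C1OC[C@@H](Cc2ccccc2)[N-]1 | intermediate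
16 | (R)-4-benzyl-3-[(benzyloxy)acetyl]oxazolidin-2-one | O=C(COCc1ccccc1)N1C(=O)OC[C@H]1Cc1ccccc1 | intermediate
17 | sodium (Z)-1-[(R)-4-benzyl-2-oxooxazolidin-3-yl]-2-(benzyloxy)ethen-1-olate | [Na+].[O-]/C(=C\OCc1ccccc1)N1C(=O)OC[C@H]1Cc1ccccc1 | intermediate
18 | (R)-4-benzyl-3-[(S)-2-(benzyloxy)-3-[2-(benzyloxy)-6-bromo-4-(methoxymethoxy)phenyl]propanoyl]oxazolidin-2-one | COCOc1cc(OCc2ccccc2)c(C[C@H](OCc2ccccc2)C(=O)N2C(=O)OC[C@H]2Cc2ccccc2)c(Br)c1 | intermediate
19 | (S)-2-(benzyloxy)-3-[2-(benzyloxy)-6-bromo-4-(methoxymethoxy)phenyl]-N-methoxy-N-methylpropanamide | COCOc1cc(OCc2ccccc2)c(C[C@H](OCc2ccccc2)C(=O)N(C)OC)c(Br)c1 | intermediate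
20 | [4-(benzyloxy)-3-(methoxymethoxy)phenyl]magnesium bromide | COCOc1cc([Mg]Br)ccc1OCc1ccccc1 | intermediate
21 | (S)-2-(benzyloxy)-1-[4-(benzyloxy)-3-(methoxymethoxy)phenyl]-3-[2-(benzyloxy)-6-bromo-4-(methoxymethoxy)phenyl]propan-1-one | COCOc1cc(OCc2ccccc2)c(C[C@H](OCc2ccccc2)C(=O)c2ccc(OCc3ccccc3)c(OCOC)c2)c(Br)c1 | intermediate
22 | (1R,2S)-2-(benzyloxy)-1-[4-(benzyloxy)-3-(methoxymethoxy)phenyl]-3-[2-(benzyloxy)-6-bromo-4-(methoxymethoxy)phenyl]propan-1-ol | COCOc1cc(OCc2ccccc2)c(C[C@H](OCc2ccccc2)[C@H](O)c2ccc(OCc3ccccc3)c(OCOC)c2)c(Br)c1 | intermediate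
23 | (2R,3S)-3,5-bis(benzyloxy)-2-[4-(benzyloxy)-3-(methoxymethoxy)phenyl]-7-(methoxymethoxy)chromane | COCOc1cc(OCc2ccccc2)c2c(c1)O[C@H](c1ccc(OCc3ccccc3)c(OCOC)c1)[C@@H](OCc1ccccc1)C2 | intermediate
24 | (2R,3S)-3,5-bis(benzyloxy)-2-[4-(benzyloxy)-3-hydroxyphenyl]chroman-7-ol | Oc1cc(OCc2ccccc2)c2c(c1)O[C@H](c1ccc(OCc3ccccc3)c(O)c1)[C@@H](OCc1ccccc1)C2 | intermediate
25 | 3,4,5-tris(benzyloxy)benzoic acid | OC(=O)c1cc(OCc2ccccc2)c(OCc2ccccc2)c(OCc2ccccc2)c1 | starting material
26 | (2R,3S)-3,5-bis(benzyloxy)-2-[4-(benzyloxy)-3-[3,4,5-tris(benzyloxy)benzoyloxy]phenyl]chroman-7-yl 3,4,5-tris(benzyloxy)benzoate | O=C(Oc1cc(OCc2ccccc2)c2c(c1)O[C@H](c1ccc(OCc3ccccc3)c(OC(=O)c3cc(OCc4ccccc4)c(OCc4ccccc4)c(OCc4ccccc4)c3)c1)[C@@H](OCc1ccccc1)C2)c1cc(OCc2ccccc2)c(OCc2ccccc2)c(OCc2ccccc2)c1 | intermediate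
27 | catechin 7,3'-di-O-gallate, (2R,3S)-3,5-dihydroxy-2-[4-hydroxy-3-(3,4,5-trihydroxybenzoyloxy)phenyl]chroman-7-yl 3,4,5-trihydroxybenzoate | O=C(Oc1cc(O)c2c(c1)O[C@H](c1ccc(O)c(OC(=O)c3cc(O)c(O)c(O)c3)c1)[C@@H](O)C2)c1cc(O)c(O)c(O)c1 | target

**Step count**

Total: 17 steps. Longest linear sequence: 13 steps (steps 1 to 5 and 10 to 17, from 5-bromoresorcinol).

**Steps most likely to fail**

Step 14. The aryl(alkoxo)palladium intermediate may undergo β-hydride elimination, returning the ketone and a debrominated arene, or oxidative addition into the electron-rich, ortho-substituted bromide may stall. The fallback forms the ring C ether from the other side, at O1–C2, without an aryl–palladium alkoxide. It sets out from ketone 21. Reduction with KBH(s-Bu)3 in THF at −78 °C under Felkin–Anh control should give the syn (1S,2S) alcohol F1. Miyaura borylation (B2pin2, Pd(dppf)Cl2, KOAc, dioxane, 80 °C) converts the bromide into the pinacol boronate F2, and oxidation with NaBO3·4H2O in THF/H2O gives the phenol F3. Mitsunobu cyclisation (PPh3, DIAD, THF, 0 °C) then displaces the activated benzylic hydroxyl by the phenol oxygen with inversion, turning (1S) into (2R), and the route is rejoined at chroman 23.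

Step 10. The thermally labile glycolate enolate may decompose before the di-ortho-substituted benzylic bromide is consumed, and the electron-rich bromide may ionise and self-condense. The fallback sets C3 by catalytic asymmetric hydrogenation instead of enolate alkylation and avoids the benzylic bromide. It sets out from aldehyde 5. Horner–Wadsworth–Emmons olefination with methyl 2-(benzyloxy)-2-(dimethoxyphosphoryl)acetate (LiN(SiMe3)2, THF, −78 °C to rt) should give the (Z)-α-benzyloxy acrylate F4. Saponification (LiOH, THF/H2O) gives the acrylic acid F5. Asymmetric hydrogenation of this α-alkoxy acrylic acid ([Rh(cod)2]BF4 with a chiral ferrocenyl bisphosphine of the Walphos family, H2, MeOH; ligand enantiomer chosen to deliver the S acid) gives the (S)-2-benzyloxy acid F6. Amide coupling with MeNH(OMe)·HCl (EDC·HCl, HOBt, i-Pr2NEt, CH2Cl2) rejoins the route at Weinreb amide 19.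

Step 11. The aluminium amide may attack the ring carbonyl of the oxazolidinone and open the auxiliary, because the acyl carbonyl is flanked by a branched α-carbon and has no β-hydroxyl to direct the reagent. The fallback removes the auxiliary reductively and builds the ketone through the aldehyde. It sets out from imide 18. LiBH4 in THF/MeOH at 0 °C should give the primary alcohol F7 and the recovered auxiliary. Dess–Martin oxidation gives the α-benzyloxy aldehyde F8. Addition of arylmagnesium bromide 20 (THF, −78 °C) gives the secondary alcohol F9 as a mixture of C1 epimers. A second Dess–Martin oxidation removes that stereocentre and rejoins the route at ketone 21, so steps 11 and 12 are both bypassed.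

**Further compounds**

F1 | step 14 | (1S,2S)-2-(benzyloxy)-1-[4-(benzyloxy)-3-(methoxymethoxy)phenyl]-3-[2-(benzyloxy)-6-bromo-4-(methoxymethoxy)phenyl]propan-1-ol | COCOc1cc(OCc2ccccc2)c(C[C@H](OCc2ccccc2)[C@@H](O)c2ccc(OCc3ccccc3)c(OCOC)c2)c(Br)c1
F2 | step 14 | (1S,2S)-2-(benzyloxy)-1-[4-(benzyloxy)-3-(methoxymethoxy)phenyl]-3-[2-(benzyloxy)-4-(methoxymethoxy)-6-(4,4,5,5-tetramethyl-1,3,2-dioxaborolan-2-yl)phenyl]propan-1-ol | COCOc1cc(OCc2ccccc2)c(C[C@H](OCc2ccccc2)[C@@H](O)c2ccc(OCc3ccccc3)c(OCOC)c2)c(B2OC(C)(C)C(C)(C)O2)c1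
F3 | step 14 | (1S,2S)-2-(benzyloxy)-1-[4-(benzyloxy)-3-(methoxymethoxy)phenyl]-3-[2-(benzyloxy)-6-hydroxy-4-(methoxymethoxy)phenyl]propan-1-ol | COCOc1cc(OCc2ccccc2)c(C[C@H](OCc2ccccc2)[C@@H](O)c2ccc(OCc3ccccc3)c(OCOC)c2)c(O)c1
F4 | step 10 | methyl (Z)-2-(benzyloxy)-3-[2-(benzyloxy)-6-bromo-4-(methoxymethoxy)phenyl]prop-2-enoate | COC(=O)/C(OCc1ccccc1)=C/c1c(Br)cc(OCOC)cc1OCc1ccccc1
F5 | step 10 | (Z)-2-(benzyloxy)-3-[2-(benzyloxy)-6-bromo-4-(methoxymethoxy)phenyl]prop-2-enoic acid | OC(=O)/C(OCc1ccccc1)=C/c1c(Br)cc(OCOC)cc1OCc1ccccc1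
F6 | step 10 | (S)-2-(benzyloxy)-3-[2-(benzyloxy)-6-bromo-4-(methoxymethoxy)phenyl]propanoic acid | COCOc1cc(OCc2ccccc2)c(C[C@H](OCc2ccccc2)C(=O)O)c(Br)c1
F7 | step 11 | (S)-2-(benzyloxy)-3-[2-(benzyloxy)-6-bromo-4-(methoxymethoxy)phenyl]propan-1-ol | COCOc1cc(OCc2ccccc2)c(C[C@H](OCc2ccccc2)CO)c(Br)c1
F8 | step 11 | (S)-2-(benzyloxy)-3-[2-(benzyloxy)-6-bromo-4-(methoxymethoxy)phenyl]propanal | COCOc1cc(OCc2ccccc2)c(C[C@H](OCc2ccccc2)C=O)c(Br)c1
F9 | step 11 | (2S)-2-(benzyloxy)-1-[4-(benzyloxy)-3-(methoxymethoxy)phenyl]-3-[2-(benzyloxy)-6-bromo-4-(methoxymethoxy)phenyl]propan-1-ol, both C1 epimers | COCOc1cc(OCc2ccccc2)c(C[C@H](OCc2ccccc2)C(O)c2ccc(OCc3ccccc3)c(OCOC)c2)c(Br)c1
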